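The complex with two exchanged is reached through the complex with one exchanged, and each exchange uses one incoming ligand and frees one leaving ligand, which the scavenger removes.

in all of them: starting complex 0.10 M

|  | incoming ligand | scavenger | remark | time |
|---|---|---|---|---|
| Sunday's | 0.059 M | 0.080 M | run made earlier |  |
| Wednesday's | 0.12 M | 0.080 M | run made earlier |  |
| midnight | 0.300 M | 0.0800 M |  | 50 h |
| spring | 0.250 M | 0.0800 M |  | 50 h |
| autumn | 0.0500 M | 0.0800 M |  | 50 h |

- Sunday's (time / h: complex with one exchanged / %, starting complex / %): 10.0: 10.4, 82.2; 20.0: 15.7, 74.2; 30.0: 18.1, 70.2; 40.0: 17.2, 67.9; 48.0: 18.9, 67.0
- Wednesday's (time / h: complex with one exchanged / %, starting complex / %): 4.00: 9.1, 78.7; 12.0: 16.5, 62.9; 25.0: 18.8, 51.7; 40.0: 19.2, 42.7; 48.0: 20.6, 41.3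

(standard deviation of a reading: 1 percentage point)

- which of these holds the largest part of the starting complex at the end of midnight (complex with two exchanged / complex with one exchanged / starting complex)
- which of these holds the largest part of the starting complex at the end of spring (complex with two exchanged / complex with one exchanged / starting complex)
- which of these holds the largest part of the starting complex at the end of autumn (complex with two exchanged / complex with one exchanged / starting complex)
- complex with one exchanged at the end of autumn, in percent of the starting complex charged

- for leaving ligand the idle adduct is counted in
- on the list of suspects stand: starting complex + incoming ligand <-> leaving ligand + complex with one exchanged; complex with one exchanged + incoming ligand <-> leaving ligand + complex with two exchanged; leaving ligand + starting complex <-> idle adduct; scavenger + leaving ligand -> scavenged by-product; incoming ligand <-> dormant form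

So one ratio is worth reading first: the scavenger cover, scavenger charged over incoming ligand charged, which is 1.60 for autumn. The crossing lies at a cover of one: above it, the exchanges cannot free enough leaving ligand to use up the scavenger, while below it the scavenger can become the limiting reagent. Autumn stands on the same side as Sunday's run at 1.36. Apart from that, autumn's charge of incoming ligand, 0.0500 M, lies just below Sunday's 0.059 M, and on this closeness of charge, not on the side of the crossing, this reckoning puts autumn's complex with one exchanged just under Sunday's last reading of 18.9%, with starting complex leading. Midnight at 0.267 and spring at 0.320 lie below the crossing.

The forecast names complex with two exchanged for midnight, complex with two exchanged for spring and starting complex for autumn, with 17% of complex with one exchanged in autumn, on the ground that “Autumn's 0.050 M lies just below Sunday's 0.059 M”.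

The flasks give complex with two exchanged at midnight, complex with two exchanged in spring and starting complex in autumn, with 17.3% of complex with one exchanged in autumn. The forecast stands.

    starting complex + incoming ligand ⇌ leaving ligand + complex with one exchanged (K = 0.974, k = 0.00750 M⁻¹ min⁻¹)
    complex with one exchanged + incoming ligand ⇌ leaving ligand + complex with two exchanged (K = 0.800, k = 0.0234 M⁻¹ min⁻¹)
    leaving ligand + starting complex ⇌ idle adduct, settled at all times (K = 27.0 M⁻¹)
    scavenger + leaving ligand → scavenged by-product (k = 0.175 M⁻¹ min⁻¹)
    incoming ligand ⇌ dormant form (K = 0.572, k = 0.00202 min⁻¹)

Autumn, at its cover of 1.60, ends with 53% of its scavenger. At 50.0 h, free leaving ligand there has a half-life of 1.6 h by the scavenger, while the first exchange relaxes with a half-life of 16.3 h, ten times as long.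

A neighbour of autumn with 0.20 M of incoming ligand has a cover of 0.400, below the crossing, so its scavenger can be used up and autumn's outcome need not hold. That neighbour flask ends with 0.093% of its scavenger, 45.3% of complex with two exchanged against 19.6% of starting complex, and 23.3% of complex with one exchanged.

The readings are simulated with made-up constants, and the scatter is random.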